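Ring B (spiro C6, C7H2, C8HBr, C9(Me)Cl, C10H2, C11HOH) is opened between C10 and C11. With C9 taken back to a ketone, the C11 carbinol and C9 form a β-hydroxy ketone, so the bond is made by an intramolecular aldol addition of a methyl ketone enolate onto the neopentylic aldehyde on the spiro carbon. This one operation closes ring B and sets C11 against the finished ring A; the C9 ketone then delivers the C8=C9 alkene for anti bromochlorination. The precursor is a monocyclic bromocyclohexane keto aldehyde, made by an enantioselective bromonium polyene cyclization of a neryl-type tert-butyl carbonate that sets all three ring A stereocentres at once.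

Key step: step 8

Remark on labels: ring A = C1 (CMe2), C2 (CHBr), C3, C4, C5 (C(Me)–O), C6 (spiro); ring B = C6, C7, C8 (CHBr), C9 (C(Me)Cl), C10, C11 (CH–O). Names of the spiro compounds 17–22 use these labels as locants.

Assumption: the antipode of the thiophosphoramide catalyst that gives the (2R)-bromide is used in step 4; its sense of induction on this substrate has to be established, and the mirror-image catalyst would give the enantiomeric series.

**Route**

Step 1
Reactants: 1 but-2-yn-1-ol; 2 2-(2-bromoethyl)-2-methyl-1,3-dioxolane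
Product: 5 (Z)-3-iodo-2-[2-(2-methyl-1,3-dioxolan-2-yl)ethyl]but-2-en-1-ol, via ketal Grignard reagent 3 (not isolated), via alkenylmagnesium chelate 4 (not isolated)
Conditions: 2 (3 equiv), Mg, THF, rt; then 1, CuI (copper monoiodide, 10 mol %), THF, −10 °C to reflux; then I2, −40 to 0 °C; aqueous Na2S2O3 work-up
Reagents that add atoms: iodine, II
Why: Copper-catalysed anti-carbomagnesiation of a propargylic alcohol: the magnesium alkoxide directs the alkyl group to the carbinol-side alkyne carbon and magnesium to the distal carbon in a five-membered chelate, and iodinolysis with retention should give the (Z)-iodide that fixes the later alkene geometry.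

Step 2
Reactants: 5 (Z)-3-iodo-2-[2-(2-methyl-1,3-dioxolan-2-yl)ethyl]but-2-en-1-ol; 6 5-bromo-2-methylpent-2-ene
Product: 8 (2Z)-3,7-dimethyl-2-[2-(2-methyl-1,3-dioxolan-2-yl)ethyl]octa-2,6-dien-1-ol, via organozinc bromide 7 (not isolated)
Conditions: 6, Zn dust, LiCl, THF, 40 °C; then 5, PdCl2(dppf) (dppf = 1,1′-bis(diphenylphosphino)ferrocene, 5 mol %), THF, 50 °C
Reagents that add atoms: none
Why: Negishi sp2–sp3 coupling with retention of alkene geometry should place the homoprenyl chain cis to the CH2OH group (neryl-type geometry); the free hydroxyl is tolerated by the alkylzinc halide.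

Step 3
Reactants: 8 (2Z)-3,7-dimethyl-2-[2-(2-methyl-1,3-dioxolan-2-yl)ethyl]octa-2,6-dien-1-ol
Product: 9 tert-butyl (2Z)-3,7-dimethyl-2-[2-(2-methyl-1,3-dioxolan-2-yl)ethyl]octa-2,6-dien-1-yl carbonate
Conditions: Boc2O, DMAP (10 mol %), MeCN, rt
Reagents that add atoms: di-tert-butyl dicarbonate, CC(C)(C)OC(=O)OC(=O)OC(C)(C)C
Why: DMAP-catalysed acylation of the primary allylic alcohol installs the tert-butyl carbonate that later terminates the cyclization.

Step 4
Reactants: 9 tert-butyl (2Z)-3,7-dimethyl-2-[2-(2-methyl-1,3-dioxolan-2-yl)ethyl]octa-2,6-dien-1-yl carbonate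
Product: 10 (4aR,6R,8aR)-6-bromo-5,5,8a-trimethyl-4a-[2-(2-methyl-1,3-dioxolan-2-yl)ethyl]hexahydro-4H-1,3-benzodioxin-2-one (cis-fused)
Conditions: DBDMH (1.1 equiv), chiral BINOL-derived thiophosphoramide (10 mol %), toluene/CH2Cl2, −78 °C
Reagents that add atoms: 1,3-dibromo-5,5-dimethylhydantoin (DBDMH), CC1(C)N(Br)C(=O)N(Br)C1=O
Why: Proposed new method: a chiral Lewis-basic thiophosphoramide should pass Br+ from DBDMH enantioselectively to the terminal trisubstituted alkene (the tetrasubstituted alkene is shielded and deactivated by its allylic carbonate); the bromonium ion is opened by the (Z)-tetrasubstituted alkene through a chair with bromine equatorial, anti addition across C5=C6 puts C5–O equatorial and the CH2O arm axial, and the tert-butyl carbonate carbonyl closes the cis-fused cyclic carbonate with loss of isobutene, so C2, C5 and C6 are set together; the closest known reaction types are the chiral Lewis-base-catalysed enantioselective bromocyclization of polyprenyl arenes and phenols and the racemic bromonium polyene cyclization terminated by tert-butyl carbonates.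

Step 5
Reactants: 10 (4aR,6R,8aR)-6-bromo-5,5,8a-trimethyl-4a-[2-(2-methyl-1,3-dioxolan-2-yl)ethyl]hexahydro-4H-1,3-benzodioxin-2-one
Product: 11 (1R,2R,4R)-4-bromo-2-(hydroxymethyl)-1,3,3-trimethyl-2-[2-(2-methyl-1,3-dioxolan-2-yl)ethyl]cyclohexan-1-ol
Conditions: K2CO3, MeOH, rt
Reagents that add atoms: none
Why: Base-catalysed transesterification (methanolysis) of the cyclic carbonate should free the tertiary and primary hydroxyls without touching the ketal or the hindered secondary bromide.

Step 6
Reactants: 11 (1R,2R,4R)-4-bromo-2-(hydroxymethyl)-1,3,3-trimethyl-2-[2-(2-methyl-1,3-dioxolan-2-yl)ethyl]cyclohexan-1-ol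
Product: 12 (1S,3R,6R)-3-bromo-6-hydroxy-2,2,6-trimethyl-1-[2-(2-methyl-1,3-dioxolan-2-yl)ethyl]cyclohexane-1-carbaldehyde
Conditions: TEMPO (10 mol %), PhI(OAc)2, CH2Cl2, rt
Reagents that add atoms: none
Why: Nitroxyl-catalysed oxidation is selective for the primary alcohol over the tertiary one and should stop at the non-enolisable aldehyde.

Step 7
Reactants: 12 (1S,3R,6R)-3-bromo-6-hydroxy-2,2,6-trimethyl-1-[2-(2-methyl-1,3-dioxolan-2-yl)ethyl]cyclohexane-1-carbaldehyde
Product: 14 (1S,3R,6R)-3-bromo-2,2,6-trimethyl-1-(3-oxobutyl)-6-(triethylsilyloxy)cyclohexane-1-carbaldehyde, via silyl ether ketal aldehyde 13 (not isolated)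
Conditions: Et3SiOTf, 2,6-lutidine, CH2Cl2, −78 °C; then PPTS, acetone/H2O, 40 °C
Reagents that add atoms: triethylsilyl trifluoromethanesulfonate, CC[Si](CC)(CC)OS(=O)(=O)C(F)(F)F; water, O
Why: Silyl triflate silylation of the hindered tertiary alcohol blocks retro-aldol cleavage and later ether formation, and mild acid-catalysed ketal hydrolysis then frees the methyl ketone while the tertiary silyl ether survives.

Step 8
Reactants: 14 (1S,3R,6R)-3-bromo-2,2,6-trimethyl-1-(3-oxobutyl)-6-(triethylsilyloxy)cyclohexane-1-carbaldehyde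
Product: 17 (2R,5R,6R,11S)-2-bromo-1,1,5-trimethyl-5,11-bis(triethylsilyloxy)spiro[5.5]undecan-9-one, via lithium enolate 15 (not isolated), via lithium aldolate 16 (not isolated)
Conditions: LiN(SiMe3)2 (1.1 equiv), THF, −78 °C; then Et3SiOTf (1.2 equiv), −78 °C
Reagents that add atoms: triethylsilyl trifluoromethanesulfonate, CC[Si](CC)(CC)OS(=O)(=O)C(F)(F)F
Why: A kinetic lithium enolate is formed at the methyl group (C10) and adds to the non-enolisable aldehyde (C11) through a closed, lithium-bridged six-membered transition state fused to the forming carbocycle, and the aldolate is silylated in the flask so that neither retro-aldol cleavage nor dehydration can follow. The closest known reaction type is the intramolecular aldol addition of a lithium enolate, the ring-closing half of a Robinson spiroannulation stopped at the ketol. Ring B closes in the 6-(enolendo)-exo-trig mode. The new stereocentre C11 is controlled by the spiro ring A: the forming chair should carry the C5 carbon axial and the CMe2 carbon equatorial (the alternative pushes a methyl group over the ring), and the bridged transition state holds the aldehyde oxygen axial and anti to C5, which gives (11S). The step needs the C10 rather than the C8 enolate to react and the aldehyde to act only as acceptor; the first is secured because only C10 can close an unstrained ring (C8 would give a cyclobutanol), the second by the quaternary C6 (no aldehyde enolate) and by the silyl ether on the C5 oxygen (no retro-aldol, no chelation).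

Step 9
Reactants: 17 (2R,5R,6R,11S)-2-bromo-1,1,5-trimethyl-5,11-bis(triethylsilyloxy)spiro[5.5]undecan-9-one
Product: 19 (2R,5R,6R,11S)-2-bromo-1,1,5-trimethyl-5,11-bis(triethylsilyloxy)spiro[5.5]undec-8-en-9-yl trifluoromethanesulfonate, via potassium enolate 18 (not isolated)
Conditions: KN(SiMe3)2 (1.2 equiv), THF, −78 °C; then PhNTf2, −78 to 0 °C; aqueous NH4Cl work-up
Reagents that add atoms: N-phenylbis(trifluoromethanesulfonimide), O=S(=O)(N(c1ccccc1)S(=O)(=O)C(F)(F)F)C(F)(F)F
Why: Kinetic enolate formation with a bulky amide base should occur at the less hindered C8 methylene (C10 is flanked by the silyloxy-bearing C11 next to the spiro centre), and O-sulfonylation then gives the C8=C9 enol triflate.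

Step 10
Reactants: 19 (2R,5R,6R,11S)-2-bromo-1,1,5-trimethyl-5,11-bis(triethylsilyloxy)spiro[5.5]undec-8-en-9-yl trifluoromethanesulfonate
Product: 20 (2R,5R,6R,11S)-2-bromo-1,1,5,9-tetramethyl-5,11-bis(triethylsilyloxy)spiro[5.5]undec-8-ene
Conditions: MeZnCl (2 equiv), Pd(PPh3)4 (5 mol %), LiCl, THF, 50 °C
Reagents that add atoms: methylzinc chloride, C[Zn]Cl
Why: Negishi methylation of the enol triflate; zerovalent palladium should insert into the C–OTf bond far faster than into the hindered secondary alkyl bromide.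

Step 11
Reactants: 20 (2R,5R,6R,11S)-2-bromo-1,1,5,9-tetramethyl-5,11-bis(triethylsilyloxy)spiro[5.5]undec-8-ene
Product: 22 (2R,5R,6R,8S,9S,11S)-2,8-dibromo-9-chloro-1,1,5,9-tetramethylspiro[5.5]undecane-5,11-diol, via bis-silyl bromochloride 21 (not isolated)
Conditions: NBS, Me3SiCl, CH2Cl2, −78 °C; then HF·pyridine, THF, 0 °C to rt
Reagents that add atoms: N-bromosuccinimide, O=C1CCC(=O)N1Br; chlorotrimethylsilane, C[Si](C)(C)Cl
Why: Electrophilic bromochlorination with BrCl formed in the flask: the bromonium ion should form on the ring B face away from the axial C5 carbon and chloride should open it at the tertiary C9 from the opposite face (anti addition), which sets C8 and C9, and fluoride then removes both silyl ethers.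

**Compound list**

1 | but-2-yn-1-ol | CC#CCO | starting material
2 | 2-(2-bromoethyl)-2-methyl-1,3-dioxolane | CC1(CCBr)OCCO1 | starting material
3 | [2-(2-methyl-1,3-dioxolan-2-yl)ethyl]magnesium bromide | CC1(CC[Mg]Br)OCCO1 | intermediate (not isolated)
4 | bromomagnesium (Z)-3-(bromomagnesio)-2-[2-(2-methyl-1,3-dioxolan-2-yl)ethyl]but-2-en-1-olate | C/C([Mg]Br)=C(/CO[Mg]Br)CCC1(C)OCCO1 | intermediate (not isolated)
5 | (Z)-3-iodo-2-[2-(2-methyl-1,3-dioxolan-2-yl)ethyl]but-2-en-1-ol | C/C(I)=C(/CO)CCC1(C)OCCO1 | intermediate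
6 | 5-bromo-2-methylpent-2-ene | CC(C)=CCCBr | starting material
7 | (4-methylpent-3-en-1-yl)zinc bromide | CC(C)=CCC[Zn]Br | intermediate (not isolated)
8 | (2Z)-3,7-dimethyl-2-[2-(2-methyl-1,3-dioxolan-2-yl)ethyl]octa-2,6-dien-1-ol | CC(C)=CCC/C(C)=C(\CO)CCC1(C)OCCO1 | intermediate
9 | tert-butyl (2Z)-3,7-dimethyl-2-[2-(2-methyl-1,3-dioxolan-2-yl)ethyl]octa-2,6-dien-1-yl carbonate | CC(C)=CCC/C(C)=C(\COC(=O)OC(C)(C)C)CCC1(C)OCCO1 | intermediate
10 | (4aR,6R,8aR)-6-bromo-5,5,8a-trimethyl-4a-[2-(2-methyl-1,3-dioxolan-2-yl)ethyl]hexahydro-4H-1,3-benzodioxin-2-one | CC1(C)[C@H](Br)CC[C@@]3(C)OC(=O)OC[C@@]13CCC2(C)OCCO2 | intermediate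
11 | (1R,2R,4R)-4-bromo-2-(hydroxymethyl)-1,3,3-trimethyl-2-[2-(2-methyl-1,3-dioxolan-2-yl)ethyl]cyclohexan-1-ol | CC1(C)[C@H](Br)CC[C@@](C)(O)[C@]1(CO)CCC2(C)OCCO2 | intermediate
12 | (1S,3R,6R)-3-bromo-6-hydroxy-2,2,6-trimethyl-1-[2-(2-methyl-1,3-dioxolan-2-yl)ethyl]cyclohexane-1-carbaldehyde | CC1(C)[C@H](Br)CC[C@@](C)(O)[C@]1(C=O)CCC2(C)OCCO2 | intermediate
13 | (1S,3R,6R)-3-bromo-2,2,6-trimethyl-1-[2-(2-methyl-1,3-dioxolan-2-yl)ethyl]-6-(triethylsilyloxy)cyclohexane-1-carbaldehyde | CC1(C)[C@H](Br)CC[C@@](C)(O[Si](CC)(CC)CC)[C@]1(C=O)CCC2(C)OCCO2 | intermediate (not isolated)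
14 | (1S,3R,6R)-3-bromo-2,2,6-trimethyl-1-(3-oxobutyl)-6-(triethylsilyloxy)cyclohexane-1-carbaldehyde | CC1(C)[C@H](Br)CC[C@@](C)(O[Si](CC)(CC)CC)[C@]1(C=O)CCC(C)=O | intermediate
15 | lithium enolate of 14 at the methyl group of the ketone | CC1(C)[C@H](Br)CC[C@@](C)(O[Si](CC)(CC)CC)[C@]1(C=O)CCC(=C)O[Li] | intermediate (not isolated)
16 | lithium (2R,5R,6R,11S)-2-bromo-1,1,5-trimethyl-9-oxo-5-(triethylsilyloxy)spiro[5.5]undecan-11-olate | CC1(C)[C@H](Br)CC[C@@](C)(O[Si](CC)(CC)CC)[C@]12CCC(=O)C[C@@H]2O[Li] | intermediate (not isolated)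
17 | (2R,5R,6R,11S)-2-bromo-1,1,5-trimethyl-5,11-bis(triethylsilyloxy)spiro[5.5]undecan-9-one | CC1(C)[C@H](Br)CC[C@@](C)(O[Si](CC)(CC)CC)[C@]12CCC(=O)C[C@@H]2O[Si](CC)(CC)CC | intermediate
18 | potassium C8=C9 enolate of 17 | CC1(C)[C@H](Br)CC[C@@](C)(O[Si](CC)(CC)CC)[C@]12CC=C(O[K])C[C@@H]2O[Si](CC)(CC)CC | intermediate (not isolated)
19 | (2R,5R,6R,11S)-2-bromo-1,1,5-trimethyl-5,11-bis(triethylsilyloxy)spiro[5.5]undec-8-en-9-yl trifluoromethanesulfonate | CC1(C)[C@H](Br)CC[C@@](C)(O[Si](CC)(CC)CC)[C@]12CC=C(OS(=O)(=O)C(F)(F)F)C[C@@H]2O[Si](CC)(CC)CC | intermediate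
20 | (2R,5R,6R,11S)-2-bromo-1,1,5,9-tetramethyl-5,11-bis(triethylsilyloxy)spiro[5.5]undec-8-ene | CC1(C)[C@H](Br)CC[C@@](C)(O[Si](CC)(CC)CC)[C@]12CC=C(C)C[C@@H]2O[Si](CC)(CC)CC | intermediate
21 | (2R,5R,6R,8S,9S,11S)-2,8-dibromo-9-chloro-1,1,5,9-tetramethyl-5,11-bis(triethylsilyloxy)spiro[5.5]undecane | CC1(C)[C@H](Br)CC[C@@](C)(O[Si](CC)(CC)CC)[C@]12C[C@H](Br)[C@@](C)(Cl)C[C@@H]2O[Si](CC)(CC)CC | intermediate (not isolated)
22 | (2R,5R,6R,8S,9S,11S)-2,8-dibromo-9-chloro-1,1,5,9-tetramethylspiro[5.5]undecane-5,11-diol; systematic: (1R,4R,6R,7S,9S,10S)-4,10-dibromo-9-chloro-1,5,5,9-tetramethylspiro[5.5]undecane-1,7-diol | CC1(C)[C@H](Br)CC[C@@](C)(O)[C@]12C[C@H](Br)[C@@](C)(Cl)C[C@@H]2O | target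

**Totals and risks**

Total step count: 11. Longest linear sequence: 11 steps (from 1 or 2 to 22).

Steps most likely to fail:

1. Step 4 (bears the label). What may go wrong: weak enantiofacial discrimination in the Br+ transfer, or competing bromination of the tetrasubstituted alkene. The fallback uses known chemistry, sets out from 9 and comes back at 11. Compound 9 is cyclized without asymmetric induction with Et2SBr·SbBrCl5 in MeNO2 at −25 °C to the racemic carbonate F1. Methanolysis (K2CO3, MeOH) gives the racemic ketal diol F2. Its primary hydroxyl is esterified with (S)-O-acetylmandelic acid (DCC, DMAP), the two diastereomers are separated by chromatography, and the mandelate ester F3 of the wanted enantiomer is cleaved with K2CO3 in MeOH to give 11.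

2. Step 11. What may go wrong: poor facial selectivity in bromonium formation, or capture of the bromonium ion at the secondary carbon. The fallback sets out from 20 and comes back at 21. The two carbon–halogen bonds are made one after the other: NBS in aqueous THF should give the bromohydrin F4 (water opens the bromonium ion at the tertiary C9), and SOCl2 in CH2Cl2 at −20 °C should replace the tertiary hydroxyl by chloride with retention through the bromine-bridged cation, giving 21, which is desilylated as in step 11.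

3. Step 8. What may go wrong: retro-aldol loss or dehydration of the aldolate before it is silylated, or poor facial selectivity at the aldehyde. The fallback sets out from 14 and comes back at 17. Aldol condensation (KOH, MeOH) should give the spiro enone F5. Weitz–Scheffer epoxidation (H2O2, NaOH, MeOH) from the face away from the axial C5 carbon should give the epoxy ketone F6. SmI2 in THF/MeOH at −90 °C opens the epoxide at the carbon next to the ketone to give the ketol F7, and Et3SiOTf with 2,6-lutidine then gives 17.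

Further compounds
F1 | step 4 | racemic 6-bromo-5,5,8a-trimethyl-4a-[2-(2-methyl-1,3-dioxolan-2-yl)ethyl]hexahydro-4H-1,3-benzodioxin-2-one (relative configuration of 10, one enantiomer drawn) | CC1(C)[C@H](Br)CC[C@@]3(C)OC(=O)OC[C@@]13CCC2(C)OCCO2
F2 | step 4 | racemic 4-bromo-2-(hydroxymethyl)-1,3,3-trimethyl-2-[2-(2-methyl-1,3-dioxolan-2-yl)ethyl]cyclohexan-1-ol (relative configuration of 11, one enantiomer drawn) | CC1(C)[C@H](Br)CC[C@@](C)(O)[C@]1(CO)CCC2(C)OCCO2
F3 | step 4 | (S)-O-acetylmandelate ester of 11 at the primary hydroxyl | CC1(C)[C@H](Br)CC[C@@](C)(O)[C@]1(COC(=O)[C@@H](OC(C)=O)c3ccccc3)CCC2(C)OCCO2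
F4 | step 11 | (2R,5R,6R,8S,9S,11S)-2,8-dibromo-1,1,5,9-tetramethyl-5,11-bis(triethylsilyloxy)spiro[5.5]undecan-9-ol | CC1(C)[C@H](Br)CC[C@@](C)(O[Si](CC)(CC)CC)[C@]12C[C@H](Br)[C@@](C)(O)C[C@@H]2O[Si](CC)(CC)CC
F5 | step 8 | spiro enone: 2-bromo-1,1,5-trimethyl-5-(triethylsilyloxy)spiro[5.5]undec-10-en-9-one (ring A as in 14) | CC1(C)[C@H](Br)CC[C@@](C)(O[Si](CC)(CC)CC)[C@]12CCC(=O)C=C2
F6 | step 8 | 10,11-epoxide of F5 with the oxygen on the face away from C5 | CC1(C)[C@H](Br)CC[C@@](C)(O[Si](CC)(CC)CC)[C@]12CCC(=O)[C@@H]3O[C@H]23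
F7 | step 8 | (2R,5R,6R,11S)-2-bromo-11-hydroxy-1,1,5-trimethyl-5-(triethylsilyloxy)spiro[5.5]undecan-9-one | CC1(C)[C@H](Br)CC[C@@](C)(O[Si](CC)(CC)CC)[C@]12CCC(=O)C[C@@H]2O
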